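**Retrosynthetic overview**
1. Last bond: the angelate ester on a 3β-hydroxy-2-ketone. Before that, C3 is set by hydride reduction of a ring-A diosphenol and the umbelliferyl ether is made by Mitsunobu reaction at C11.
2. C11–OH comes from hydroboration of an exocyclic C9=C11 diene (face set by the C10 methyl); the C4 gem-dimethyl comes from cuprate addition to a ring-A enone.
3. Ring A (formed second) closes by an intramolecular carbonyl-ene reaction of a C10–CH2CHO arm onto the C5 isopropenyl group.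
4. Key bond C1–C10 with the quaternary stereocentre: Claisen rearrangement of the vinyl ether of a cyclohexadienylmethanol, anti to the isopropenyl group; it also leaves the C9 exocyclic methylene.
5. Ring B is bought as (S)-(+)-carvone (C5 stereocentre), methylated, triflated and hydroxymethylated; umbelliferone and angelic acid are bought.

Assumption: the SMILES is read literally (3S,5S,9R,10R in the drimane numbering used below: ring A = C1–C5, C10; ring B = C5–C10; C11 = CH2O), i.e. the antipodal drimane series, so C5 is taken from (S)-(+)-carvone.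

**Step 1**
Reactants: 1 (S)-(+)-carvone
Product: 3 (5S)-2,6-dimethyl-5-(prop-1-en-2-yl)cyclohex-2-en-1-one as a C6 epimer mixture, via lithium dienolate 2 (not isolated)
Conditions: LiN(iPr)2, THF, −78 °C; MeI, −78 → 0 °C
Reagents that add atoms: iodomethane, CI
Why: Kinetic α′-deprotonation and enolate alkylation install the future C10 methyl; the new centre is a throw-away mixture (it becomes sp2 in step 2) and C5 is untouched.

**Step 2**
Reactants: 3
Product: 5 (3R)-2,6-dimethyl-3-(prop-1-en-2-yl)cyclohexa-1,5-dien-1-yl trifluoromethanesulfonate, via lithium dienolate 4 (not isolated)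
Conditions: LiN(iPr)2, THF, −78 → 0 °C; PhNTf2, 0 °C → rt
Reagents that add atoms: N-phenylbis(trifluoromethanesulfonimide), FC(F)(F)S(=O)(=O)N(c1ccccc1)S(=O)(=O)C(F)(F)F
Why: The only sp3 α-hydrogen is removed to give the cross-conjugated tetrasubstituted enolate, and O-sulfonylation (enol triflate formation) fixes the C9=C10 double bond.

**Step 3**
Reactants: 5
Product: 6 [(3R)-2,6-dimethyl-3-(prop-1-en-2-yl)cyclohexa-1,5-dien-1-yl]methanol
Conditions: Bu3SnCH2OH, Pd(PPh3)4 (10 mol %), LiCl, 1,4-dioxane, 100 °C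
Reagents that add atoms: (tributylstannyl)methanol, CCCC[Sn](CCCC)(CCCC)CO
Why: Stille cross-coupling of the vinyl triflate with the hydroxymethylstannane gives the primary allylic alcohol needed for the rearrangement; no stereocentre is touched.

**Step 4**
Reactants: 6
Product: 8 2-[(1R,6R)-1,3-dimethyl-2-methylidene-6-(prop-1-en-2-yl)cyclohex-3-en-1-yl]acetaldehyde, via allyl vinyl ether 7 (not isolated)
Conditions: Hg(OAc)2 (0.3 equiv), ethyl vinyl ether, reflux; evaporate; toluene (trace Et3N), 170 °C, sealed tube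
Reagents that add atoms: ethyl vinyl ether, C=COCC
Why: Transvinylation then Claisen rearrangement ([3,3]-sigmatropic) forms the C1–C10 bond and the quaternary centre on the face anti to the pseudoaxial isopropenyl group at C5 (CH2CHO trans to isopropenyl, methyl cis), as in the classical rearrangement of (2-methylcyclohexenyl)methyl vinyl ethers.

**Step 5**
Reactants: 8
Product: 9 (4aR,8aR)-7,8a-dimethyl-4,8-dimethylidene-1,2,3,4,4a,5,8,8a-octahydronaphthalen-2-ol as a C2 epimer mixture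
Conditions: Me2AlCl (1.5 equiv), CH2Cl2, −78 → −20 °C; 1 M HCl work-up
Reagents that add atoms: none
Why: Lewis-acid-promoted intramolecular carbonyl-ene reaction of the aldehyde with the isopropenyl group closes ring A through a chair transition state; the fusion is trans because the two arms were set trans in step 4 (the exocyclic diene has no allylic hydrogen and cannot compete).

**Step 6**
Reactants: 9
Product: 11 (4aR,8aR)-4,7,8a-trimethyl-8-methylidene-4a,5,8,8a-tetrahydronaphthalen-2(1H)-one, via β,γ-unsaturated ketone 10 (not isolated)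
Conditions: DMP, pyridine, CH2Cl2, 0 °C → rt; then DBU (0.3 equiv), rt, short
Reagents that add atoms: none
Why: Dess–Martin oxidation followed by base-mediated isomerisation of the exocyclic alkene into conjugation via the dienolate; brief exposure avoids enolisation at C5.

**Step 7**
Reactants: 11
Product: 12 triethyl{[(4aR,8aR)-4,4,7,8a-tetramethyl-8-methylidene-1,4,4a,5,8,8a-hexahydronaphthalen-2-yl]oxy}silane
Conditions: Me2CuLi (2.5 equiv), Et3SiCl (4 equiv), THF, −78 → −30 °C; Et3N, aq NaHCO3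
Reagents that add atoms: lithium dimethylcuprate, [Li+].C[Cu-]C; chlorotriethylsilane, CC[Si](Cl)(CC)CC
Why: Silyl-chloride-accelerated cuprate conjugate addition puts the second methyl on C4 (the same 1,3-diaxial dimethyl pattern forms from isophorone) and traps the regiodefined C2–C3 enolate as a silyl enol ether, which also masks the ketone for step 8.

**Step 8**
Reactants: 12
Product: 14 [(1R,4aR,8aR)-2,5,5,8a-tetramethyl-7-(triethylsilyloxy)-1,4,4a,5,8,8a-hexahydronaphthalen-1-yl]methanol, via alkylborane 13 (not isolated)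
Conditions: 9-BBN (1.5 equiv), THF, 0 °C → rt; NaBO3·4H2O, THF/H2O, rt
Reagents that add atoms: sodium perborate, [Na+].[Na+].O[B-]1(O)OO[B-](O)(O)OO1
Why: Hydroboration–oxidation; 9-BBN adds only to the 1,1-disubstituted diene terminus (the trisubstituted alkene and hindered enol ether are inert), with hydrogen delivered to C9 from the face opposite the axial C10 methyl, so CH2OH ends cis to that methyl (9R).

**Step 9**
Reactants: 14; 15 umbelliferone (7-hydroxy-2H-chromen-2-one)
Product: 16 7-{[(1R,4aR,8aR)-2,5,5,8a-tetramethyl-7-(triethylsilyloxy)-1,4,4a,5,8,8a-hexahydronaphthalen-1-yl]methoxy}-2H-chromen-2-one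
Conditions: PPh3, DIAD, THF, 0 °C → rt
Reagents that add atoms: none
Why: Mitsunobu etherification of the primary alcohol with the acidic phenol (pKa about 7.8); no stereocentre is involved.

**Step 10**
Reactants: 16
Product: 18 7-{[(1R,4aS,6R,8aR)-6-hydroxy-2,5,5,8a-tetramethyl-7-oxo-1,4,4a,5,6,7,8,8a-octahydronaphthalen-1-yl]methoxy}-2H-chromen-2-one (major 3α epimer), via silyloxy epoxide 17 (not isolated)
Conditions: DMDO (1.1 equiv), acetone/CH2Cl2, −78 → −40 °C; then AcOH/THF/H2O, 0 °C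
Reagents that add atoms: dimethyldioxirane, CC1(C)OO1
Why: Rubottom oxidation; the silyl enol ether is epoxidised much faster than the ring-B alkene or the coumarin, anti to the axial methyls, and the resulting 3α configuration does not matter because C3 becomes sp2 in step 11.

**Step 11**
Reactants: 18
Product: 20 7-{[(1R,4aS,8aR)-7-hydroxy-2,5,5,8a-tetramethyl-6-oxo-1,4,4a,5,6,8a-hexahydronaphthalen-1-yl]methoxy}-2H-chromen-2-one (diosphenol), via 2,3-dione 19 (not isolated)
Conditions: DMP, pyridine, CH2Cl2, rt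
Reagents that add atoms: none
Why: Dess–Martin oxidation of the α-ketol gives the 1,2-dione, which can enolise only toward C1 (C4 is quaternary) and settles as the diosphenol, leaving C3 as the sole ketone.

**Step 12**
Reactants: 20
Product: 22 7-{[(1R,4aS,6S,8aR)-6-hydroxy-2,5,5,8a-tetramethyl-7-oxo-1,4,4a,5,6,7,8,8a-octahydronaphthalen-1-yl]methoxy}-2H-chromen-2-one, via lithium enolate 21 (not isolated)
Conditions: LiN(SiMe3)2 (1.05 equiv), THF, −78 °C; NaBH4, EtOH, −40 → −10 °C; acetone then AcOH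
Reagents that add atoms: none
Why: Chemoselective carbonyl reduction: C2 is stored as an enolate that borohydride cannot reduce, so hydride adds only to C3, from the face opposite the two axial methyls as with 4,4-dimethyl-3-ketones, giving the equatorial 3β-alcohol (3S); protonation at C1 returns the C2 ketone.

**Step 13**
Reactants: 22; 23 angelic acid
Product: 25 (2S,4aR,5R,8aS)-1,1,4a,6-tetramethyl-3-oxo-5-{[(2-oxo-2H-chromen-7-yl)oxy]methyl}-1,2,3,4,4a,5,8,8a-octahydronaphthalen-2-yl (2Z)-2-methylbut-2-enoate, via mixed anhydride 24 (not isolated)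
Conditions: 23, 2,4,6-trichlorobenzoyl chloride, Et3N, toluene, rt; then 22, toluene, 75 °C (no DMAP)
Reagents that add atoms: none
Why: Yamaguchi esterification through the mixed anhydride, run without DMAP so the Z-enoate does not isomerise to tiglate, acylates the equatorial 3-hydroxyl with retention at C3.

**Compound list**
1 | (S)-(+)-carvone, (5S)-2-methyl-5-(prop-1-en-2-yl)cyclohex-2-en-1-one | CC1=CC[C@@H](CC1=O)C(C)=C | starting material
2 | lithium (3S)-6-methyl-3-(prop-1-en-2-yl)cyclohexa-1,5-dien-1-olate | CC1=CC[C@@H](C=C1[O-])C(C)=C.[Li+] | intermediate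
3 | (5S)-2,6-dimethyl-5-(prop-1-en-2-yl)cyclohex-2-en-1-one (C6 epimers) | CC1=CC[C@H](C(C)=C)C(C)C1=O | intermediate
4 | lithium (3R)-2,6-dimethyl-3-(prop-1-en-2-yl)cyclohexa-1,5-dien-1-olate | CC1=CC[C@H](C(C)=C)C(C)=C1[O-].[Li+] | intermediate
5 | (3R)-2,6-dimethyl-3-(prop-1-en-2-yl)cyclohexa-1,5-dien-1-yl trifluoromethanesulfonate | CC1=CC[C@H](C(C)=C)C(C)=C1OS(=O)(=O)C(F)(F)F | intermediate
6 | [(3R)-2,6-dimethyl-3-(prop-1-en-2-yl)cyclohexa-1,5-dien-1-yl]methanol | CC1=CC[C@H](C(C)=C)C(C)=C1CO | intermediate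
7 | [(3R)-2,6-dimethyl-3-(prop-1-en-2-yl)cyclohexa-1,5-dien-1-yl]methyl vinyl ether | CC1=CC[C@H](C(C)=C)C(C)=C1COC=C | intermediate
8 | 2-[(1R,6R)-1,3-dimethyl-2-methylidene-6-(prop-1-en-2-yl)cyclohex-3-en-1-yl]acetaldehyde | O=CC[C@@]1(C)C(=C)C(C)=CC[C@@H]1C(C)=C | intermediate
9 | (4aR,8aR)-7,8a-dimethyl-4,8-dimethylidene-1,2,3,4,4a,5,8,8a-octahydronaphthalen-2-ol (C2 epimers) | OC1C[C@@]2(C)C(=C)C(C)=CC[C@@H]2C(=C)C1 | intermediate
10 | (4aR,8aR)-7,8a-dimethyl-4,8-dimethylidene-3,4,4a,5,8,8a-hexahydronaphthalen-2(1H)-one | O=C1C[C@@]2(C)C(=C)C(C)=CC[C@@H]2C(=C)C1 | intermediate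
11 | (4aR,8aR)-4,7,8a-trimethyl-8-methylidene-4a,5,8,8a-tetrahydronaphthalen-2(1H)-one | O=C1C[C@@]2(C)C(=C)C(C)=CC[C@@H]2C(C)=C1 | intermediate
12 | triethyl{[(4aR,8aR)-4,4,7,8a-tetramethyl-8-methylidene-1,4,4a,5,8,8a-hexahydronaphthalen-2-yl]oxy}silane | C1=C(O[Si](CC)(CC)CC)C[C@@]2(C)C(=C)C(C)=CC[C@@H]2C1(C)C | intermediate
13 | 9-BBN adduct of 12 with boron on C11 and H on C9 (configuration as 14) | C1=C(O[Si](CC)(CC)CC)C[C@@]2(C)[C@H](CB3C4CCCC3CCC4)C(C)=CC[C@@H]2C1(C)C | intermediate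
14 | [(1R,4aR,8aR)-2,5,5,8a-tetramethyl-7-(triethylsilyloxy)-1,4,4a,5,8,8a-hexahydronaphthalen-1-yl]methanol | C1=C(O[Si](CC)(CC)CC)C[C@@]2(C)[C@H](CO)C(C)=CC[C@@H]2C1(C)C | intermediate
15 | umbelliferone, 7-hydroxy-2H-chromen-2-one | O=c1ccc2ccc(O)cc2o1 | starting material
16 | 7-{[(1R,4aR,8aR)-2,5,5,8a-tetramethyl-7-(triethylsilyloxy)-1,4,4a,5,8,8a-hexahydronaphthalen-1-yl]methoxy}-2H-chromen-2-one | C1=C(O[Si](CC)(CC)CC)C[C@@]2(C)[C@H](COc3ccc4ccc(=O)oc4c3)C(C)=CC[C@@H]2C1(C)C | intermediate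
17 | 2,3-epoxide of 16 on the face opposite the C10 methyl, with C2 still carrying OSiEt3 | CC[Si](CC)(CC)O[C@]12C[C@@]3(C)[C@H](COc4ccc5ccc(=O)oc5c4)C(C)=CC[C@@H]3C(C)(C)[C@H]1O2 | intermediate
18 | 7-{[(1R,4aS,6R,8aR)-6-hydroxy-2,5,5,8a-tetramethyl-7-oxo-1,4,4a,5,6,7,8,8a-octahydronaphthalen-1-yl]methoxy}-2H-chromen-2-one | O[C@H]1C(=O)C[C@@]2(C)[C@H](COc3ccc4ccc(=O)oc4c3)C(C)=CC[C@@H]2C1(C)C | intermediate
19 | 7-{[(1R,4aS,8aR)-2,5,5,8a-tetramethyl-6,7-dioxo-1,4,4a,5,6,7,8,8a-octahydronaphthalen-1-yl]methoxy}-2H-chromen-2-one | O=C1C(=O)C[C@@]2(C)[C@H](COc3ccc4ccc(=O)oc4c3)C(C)=CC[C@@H]2C1(C)C | intermediate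
20 | 7-{[(1R,4aS,8aR)-7-hydroxy-2,5,5,8a-tetramethyl-6-oxo-1,4,4a,5,6,8a-hexahydronaphthalen-1-yl]methoxy}-2H-chromen-2-one | O=C1C(O)=C[C@@]2(C)[C@H](COc3ccc4ccc(=O)oc4c3)C(C)=CC[C@@H]2C1(C)C | intermediate
21 | lithium enolate (diosphenolate) of 20 | O=C1C([O-])=C[C@@]2(C)[C@H](COc3ccc4ccc(=O)oc4c3)C(C)=CC[C@@H]2C1(C)C.[Li+] | intermediate
22 | 7-{[(1R,4aS,6S,8aR)-6-hydroxy-2,5,5,8a-tetramethyl-7-oxo-1,4,4a,5,6,7,8,8a-octahydronaphthalen-1-yl]methoxy}-2H-chromen-2-one | O[C@@H]1C(=O)C[C@@]2(C)[C@H](COc3ccc4ccc(=O)oc4c3)C(C)=CC[C@@H]2C1(C)C | intermediate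
23 | angelic acid, (2Z)-2-methylbut-2-enoic acid | C/C=C(/C)C(=O)O | starting material
24 | (2Z)-2-methylbut-2-enoic 2,4,6-trichlorobenzoic anhydride | C/C=C(/C)C(=O)OC(=O)c1c(Cl)cc(Cl)cc1Cl | intermediate
25 | (2S,4aR,5R,8aS)-1,1,4a,6-tetramethyl-3-oxo-5-{[(2-oxo-2H-chromen-7-yl)oxy]methyl}-1,2,3,4,4a,5,8,8a-octahydronaphthalen-2-yl (2Z)-2-methylbut-2-enoate | C/C=C(/C)C(=O)O[C@@H]1C(=O)C[C@@]2(C)[C@H](COc3ccc4ccc(=O)oc4c3)C(C)=CC[C@@H]2C1(C)C | target

**Totals**
Total steps: 13. Longest linear sequence: 13 (from 1; 15 and 23 are bought).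

**Steps most likely to fail**

Step 3. Transfer of the hydroxymethyl group from tin to a hindered, tetrasubstituted dienyl triflate may stall or transfer butyl instead. The fallback sets out from 5: Pd(OAc)2/PPh3-catalysed methoxycarbonylation (CO 1 atm, MeOH, Et3N, DMF, 60 °C) gives methyl (3R)-2,6-dimethyl-3-(prop-1-en-2-yl)cyclohexa-1,5-diene-1-carboxylate F1, and iBu2AlH (CH2Cl2, −78 °C) reduces it to 6, where the route is rejoined.

Step 12. If the enolate is protonated by the medium, the freed C2 ketone is reduced as well and the 2,3-diol results. The fallback sets out from 20: acylation of the enolic hydroxyl with mixed anhydride 24 (Et3N, toluene, rt) gives the enol angelate 7-{[(1R,4aS,8aR)-2,5,5,8a-tetramethyl-7-{[(2Z)-2-methylbut-2-enoyl]oxy}-6-oxo-1,4,4a,5,6,8a-hexahydronaphthalen-1-yl]methoxy}-2H-chromen-2-one F2. NaBH4/CeCl3·7H2O (MeOH, −78 °C) then reduces C3 from the same face to the (6S)-6-hydroxy enol ester F3, and imidazole (CH2Cl2, rt) moves the acyl group from the enol oxygen to the neighbouring hydroxyl with ketonisation of C2. This comes back to the route at 25 and makes step 13 unnecessary.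

Step 13. The 3-hydroxyl is neopentyl-like; forcing conditions risk Z-to-E isomerisation of the acyl donor or a base-induced ketol shift. The fallback sets out from 22: the less demanding 2-[bis(2,2,2-trifluoroethoxy)phosphoryl]propanoic acid is coupled (EDC, cat. DMAP, CH2Cl2) to give the 2-[bis(2,2,2-trifluoroethoxy)phosphoryl]propanoate of 22 F4. Still–Gennari olefination with acetaldehyde (KN(SiMe3)2, 18-crown-6, THF, −78 °C) then builds the Z-2-methylbut-2-enoate in place and comes back to the route at 25.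

**Further compounds**
F1 | step 3 | methyl (3R)-2,6-dimethyl-3-(prop-1-en-2-yl)cyclohexa-1,5-diene-1-carboxylate | CC1=CC[C@H](C(C)=C)C(C)=C1C(=O)OC
F2 | step 12 | 7-{[(1R,4aS,8aR)-2,5,5,8a-tetramethyl-7-{[(2Z)-2-methylbut-2-enoyl]oxy}-6-oxo-1,4,4a,5,6,8a-hexahydronaphthalen-1-yl]methoxy}-2H-chromen-2-one | C/C=C(/C)C(=O)OC1=C[C@@]2(C)[C@H](COc3ccc4ccc(=O)oc4c3)C(C)=CC[C@@H]2C(C)(C)C1=O
F3 | step 12 | 7-{[(1R,4aS,6S,8aR)-6-hydroxy-2,5,5,8a-tetramethyl-7-{[(2Z)-2-methylbut-2-enoyl]oxy}-1,4,4a,5,6,8a-hexahydronaphthalen-1-yl]methoxy}-2H-chromen-2-one | C/C=C(/C)C(=O)OC1=C[C@@]2(C)[C@H](COc3ccc4ccc(=O)oc4c3)C(C)=CC[C@@H]2C(C)(C)[C@@H]1O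
F4 | step 13 | (2S,4aR,5R,8aS)-1,1,4a,6-tetramethyl-3-oxo-5-{[(2-oxo-2H-chromen-7-yl)oxy]methyl}-1,2,3,4,4a,5,8,8a-octahydronaphthalen-2-yl 2-[bis(2,2,2-trifluoroethoxy)phosphoryl]propanoate (epimers at the phosphonate carbon) | CC(C(=O)O[C@@H]1C(=O)C[C@@]2(C)[C@H](COc3ccc4ccc(=O)oc4c3)C(C)=CC[C@@H]2C1(C)C)P(=O)(OCC(F)(F)F)OCC(F)(F)F
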